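## Retrosynthetic overview

1. The target is released last by fluoride cleavage of a 2-(trimethylsilyl)ethyl enol ether that masks the tetronic acid.
2. The chain is cut between the homoallylic CH2 and the Z-alkenyl carbon: a bis-furan E-homoallylic zinc reagent plus an (R)-configured Z-iodoalkenyl tetronate (Negishi coupling).
3. The only stereocentre (C5 of the butenolide) comes from a chiral-ammonium phase-transfer C5-allylation of the O-protected 3-methyltetronate with a Z-iodoallyl bromide, itself made from propargyl alcohol.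
4. The bis-furan arm comes from a B-alkyl Suzuki coupling of a 4-bromo-2-(3-furylmethyl)furan with the 9-BBN adduct of an E-bromodiene.
5. Ring order: no ring is built; both furans and the butenolide enter as purchased heterocycles.

Assumption: every compound marked "starting material" is taken as a catalogue chemical; the absolute sense of induction in step 7 must be established on the first run (chiral HPLC and correlation).

## Route

Step 1
Reactants: 1 4-bromofuran-2-carbaldehyde; 2 4-methylbenzenesulfonohydrazide; 3 furan-3-ylboronic acid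
Product: 6 4-bromo-2-(furan-3-ylmethyl)furan, via tosylhydrazone 4 (not isolated), via diazo compound 5 (not isolated)
Conditions: 2 (1.05 equiv), 1,4-dioxane, 80 °C; then K2CO3 (2 equiv), 3 (1.5 equiv), 110 °C
Reagents that add atoms: none
Why: Barluenga–Valdés reductive coupling: condensation gives tosylhydrazone 4, K2CO3 converts it (Bamford–Stevens) into diazo compound 5, and the boronic acid captures 5 by boronate formation, 1,2-furyl shift with loss of N2 and protodeboronation, so the difurylmethane forms without any transition metal and the C–Br bond survives.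

Step 2
Reactants: 7 4-bromobut-1-yne; 8 bromoethene
Product: 10 (E)-6-bromo-4-methylhexa-1,3-diene, via alkenylalane 9 (not isolated)
Conditions: Me3Al (2 equiv), Cp2ZrCl2 (20 mol%), CH2Cl2, 0 °C to rt; then 8 (1 M in THF), ZnCl2 (20 mol%), Pd(PPh3)4 (5 mol%), rt
Reagents that add atoms: trimethylaluminium, C[Al](C)C
Why: Negishi carboalumination: the Cp2ZrCl2-catalysed syn addition of Me–Al puts methyl on the internal and aluminium on the terminal alkyne carbon, and the palladium-catalysed coupling of alkenylalane 9 with vinyl bromide proceeds with retention, so the trisubstituted alkene is E; the primary C–Br bond is inert to both operations.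

Step 3
Reactants: 10 (E)-6-bromo-4-methylhexa-1,3-diene; 11 9-borabicyclo[3.3.1]nonane; 6 4-bromo-2-(furan-3-ylmethyl)furan
Product: 13 4-[(E)-6-bromo-4-methylhex-3-en-1-yl]-2-(furan-3-ylmethyl)furan, via B-alkylborane 12 (not isolated)
Conditions: 11 (1.1 equiv), THF, 0 °C to rt; then 6, Pd(dppf)Cl2 (5 mol%), K3PO4 (3 M aq), THF, 50 °C
Reagents that add atoms: none
Why: 9-BBN hydroborates only the monosubstituted terminal alkene of the diene at CH2 (anti-Markovnikov), and the B-alkyl Suzuki–Miyaura coupling takes place at the furyl C(sp2)–Br bond, whose oxidative addition is much faster than that of the primary alkyl bromide.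

Step 4
Reactants: 14 prop-2-yn-1-ol
Product: 16 (Z)-3-iodo-2-methylprop-2-en-1-ol, via alkenylmagnesium chelate 15 (not isolated)
Conditions: MeMgBr (2.5 equiv), CuI (10 mol%), Et2O, −10 °C to rt; then I2, −10 °C
Reagents that add atoms: methylmagnesium bromide, C[Mg]Br; iodine, II
Why: Duboudin–Jousseaume copper-catalysed anti-carbomagnesiation of the magnesium propargyl alkoxide delivers methyl to C2 and forms the five-membered chelate 15 in which Mg is necessarily cis to CH2O, and iodinolysis with retention fixes the Z alkene (no stereocentre).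

Step 5
Reactants: 16 (Z)-3-iodo-2-methylprop-2-en-1-ol
Product: 17 (Z)-3-bromo-1-iodo-2-methylprop-1-ene
Conditions: CBr4, PPh3, CH2Cl2, 0 °C
Reagents that add atoms: carbon tetrabromide, BrC(Br)(Br)Br
Why: Appel reaction: bromide displaces the alkoxyphosphonium at the primary allylic carbon by SN2 at 0 °C, without allylic transposition and without touching the alkenyl iodide geometry.

Step 6
Reactants: 18 4-hydroxy-3-methylfuran-2(5H)-one; 19 2-(trimethylsilyl)ethan-1-ol
Product: 20 3-methyl-4-[2-(trimethylsilyl)ethoxy]furan-2(5H)-one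
Conditions: PPh3, DIAD, THF, 0 °C to rt
Reagents that add atoms: none
Why: Mitsunobu etherification: the acidic tetronic acid (pKa about 4) is alkylated at O4 by the alkoxyphosphonium of the primary alcohol, the known regiochemistry for tetronic acids, giving the conjugated 4-alkoxybutenolide.

Step 7
Reactants: 20 3-methyl-4-[2-(trimethylsilyl)ethoxy]furan-2(5H)-one; 17 (Z)-3-bromo-1-iodo-2-methylprop-1-ene
Product: 21 (R)-5-[(Z)-3-iodo-2-methylprop-2-en-1-yl]-3-methyl-4-[2-(trimethylsilyl)ethoxy]furan-2(5H)-one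
Conditions: 4,4-dibutyl-2,6-bis(3,4,5-trifluorophenyl)-4,5-dihydro-3H-dinaphtho[2,1-c:1',2'-e]azepinium bromide (5 mol%, the enantiomer that delivers (R)-21), CsOH·H2O (5 equiv), 17 (1.3 equiv), toluene/CH2Cl2 4:1, −40 °C
Reagents that add atoms: none
Why: Proposed new method: enantioselective phase-transfer C5-alkylation of a 4-alkoxybutenolide (a vinylogous glycolate), which has not been reported; solid CsOH deprotonates C5–H at the interface (this position is cleanly lithiated by LiN(i-Pr)2, estimated pKa in the low-to-mid twenties) to give the aromatic 4-alkoxy-3-methylfuran-2-olate, which is carried into the organic phase as a tight ion pair with the C2-symmetric binaphthyl ammonium cation bound at the exocyclic oxygen, so that one face of the flat anion is walled off by a 3,4,5-trifluorophenyl group and the primary allylic bromide is attacked by C5 (C3 is blocked by methyl, and C5-selectivity is known for the lithium dienolate) in an SN2 step on the Re face to give (R) with the alkene geometry untouched, while the tertiary, shielded C5–H of the product limits dialkylation and racemisation at −40 °C; the closest known reactions are the cinchona-ammonium phase-transfer alkylation of O-benzhydryl glycolate ketones and of glycine imines, and the catalyst antipode that leads to 21 is chosen by a test reaction (both enantiomers are equally available).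

Step 8
Reactants: 13 4-[(E)-6-bromo-4-methylhex-3-en-1-yl]-2-(furan-3-ylmethyl)furan; 22 zinc; 21 (R)-5-[(Z)-3-iodo-2-methylprop-2-en-1-yl]-3-methyl-4-[2-(trimethylsilyl)ethoxy]furan-2(5H)-one
Product: 24 (R)-5-[(2Z,6E)-9-[5-(furan-3-ylmethyl)furan-3-yl]-2,6-dimethylnona-2,6-dien-1-yl]-3-methyl-4-[2-(trimethylsilyl)ethoxy]furan-2(5H)-one, via alkylzinc bromide 23 (not isolated)
Conditions: 22 (dust, 1.5 equiv), LiCl, THF, 50 °C; then 21, Pd(OAc)2 (2 mol%), SPhos (4 mol%), THF, rt
Reagents that add atoms: none
Why: LiCl-assisted zinc insertion into the primary alkyl bromide gives alkylzinc 23, which tolerates the lactone, and the Negishi C(sp3)–C(sp2) coupling with the alkenyl iodide proceeds with retention of the Z geometry under neutral conditions that cannot epimerise C5.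

Step 9
Reactants: 24 (R)-5-[(2Z,6E)-9-[5-(furan-3-ylmethyl)furan-3-yl]-2,6-dimethylnona-2,6-dien-1-yl]-3-methyl-4-[2-(trimethylsilyl)ethoxy]furan-2(5H)-one
Product: 25 (R)-5-[(2Z,6E)-9-[5-(furan-3-ylmethyl)furan-3-yl]-2,6-dimethylnona-2,6-dien-1-yl]-4-hydroxy-3-methylfuran-2(5H)-one
Conditions: Bu4NF, AcOH (1:1), THF, 0 °C to rt; aqueous work-up at pH 3
Reagents that add atoms: none
Why: Fluoride attacks silicon and triggers β-elimination (ethene and Me3SiF) that releases the tetronate, which is protonated on work-up; AcOH buffering keeps the medium non-basic so that C5–H is not epimerised, and the furans and alkenes are untouched.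

## Compound list

1 | 4-bromofuran-2-carbaldehyde | O=Cc1cc(Br)co1 | starting material
2 | 4-methylbenzenesulfonohydrazide | Cc1ccc(cc1)S(=O)(=O)NN | starting material
3 | furan-3-ylboronic acid | OB(O)c1ccoc1 | starting material
4 | N'-[(E)-(4-bromofuran-2-yl)methylidene]-4-methylbenzenesulfonohydrazide | Cc1ccc(cc1)S(=O)(=O)N/N=C/c1cc(Br)co1 | intermediate
5 | 4-bromo-2-(diazomethyl)furan | [N-]=[N+]=Cc1cc(Br)co1 | intermediate
6 | 4-bromo-2-(furan-3-ylmethyl)furan | Brc1coc(Cc2ccoc2)c1 | intermediate
7 | 4-bromobut-1-yne | BrCCC#C | starting material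
8 | bromoethene | BrC=C | starting material
9 | [(E)-4-bromo-2-methylbut-1-en-1-yl]dimethylalumane | C[Al](C)/C=C(C)/CCBr | intermediate
10 | (E)-6-bromo-4-methylhexa-1,3-diene | BrCC/C(C)=C/C=C | intermediate
11 | 9-borabicyclo[3.3.1]nonane | B1C2CCCC1CCC2 | starting material
12 | 9-[(E)-6-bromo-4-methylhex-3-en-1-yl]-9-borabicyclo[3.3.1]nonane | BrCC/C(C)=C/CCB1C2CCCC1CCC2 | intermediate
13 | 4-[(E)-6-bromo-4-methylhex-3-en-1-yl]-2-(furan-3-ylmethyl)furan | BrCC/C(C)=C/CCc1coc(Cc2ccoc2)c1 | intermediate
14 | prop-2-yn-1-ol | OCC#C | starting material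
15 | 4-methyl-2,5-dihydro-1,2-oxamagnesole (cyclic alkenylmagnesium alkoxide) | CC1=C[Mg]OC1 | intermediate
16 | (Z)-3-iodo-2-methylprop-2-en-1-ol | OC/C(C)=C\I | intermediate
17 | (Z)-3-bromo-1-iodo-2-methylprop-1-ene | BrC/C(C)=C\I | intermediate
18 | 4-hydroxy-3-methylfuran-2(5H)-one (3-methyltetronic acid) | CC1=C(O)COC1=O | starting material
19 | 2-(trimethylsilyl)ethan-1-ol | C[Si](C)(C)CCO | starting material
20 | 3-methyl-4-[2-(trimethylsilyl)ethoxy]furan-2(5H)-one | CC1=C(OCC[Si](C)(C)C)COC1=O | intermediate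
21 | (R)-5-[(Z)-3-iodo-2-methylprop-2-en-1-yl]-3-methyl-4-[2-(trimethylsilyl)ethoxy]furan-2(5H)-one | CC1=C(OCC[Si](C)(C)C)[C@@H](C/C(C)=C\I)OC1=O | intermediate
22 | zinc | [Zn] | starting material
23 | bromo{(E)-6-[5-(furan-3-ylmethyl)furan-3-yl]-3-methylhex-3-en-1-yl}zinc | Br[Zn]CC/C(C)=C/CCc1coc(Cc2ccoc2)c1 | intermediate
24 | (R)-5-[(2Z,6E)-9-[5-(furan-3-ylmethyl)furan-3-yl]-2,6-dimethylnona-2,6-dien-1-yl]-3-methyl-4-[2-(trimethylsilyl)ethoxy]furan-2(5H)-one | CC1=C(OCC[Si](C)(C)C)[C@@H](C/C(C)=C\CC/C(C)=C/CCc2coc(Cc3ccoc3)c2)OC1=O | intermediate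
25 | (R)-5-[(2Z,6E)-9-[5-(furan-3-ylmethyl)furan-3-yl]-2,6-dimethylnona-2,6-dien-1-yl]-4-hydroxy-3-methylfuran-2(5H)-one | CC1=C(O)[C@@H](C/C(C)=C\CC/C(C)=C/CCc2coc(Cc3ccoc3)c2)OC1=O | target

## Step count and risks

Total step count: 9. Longest linear sequence: 5 (steps 4, 5, 7, 8, 9).

**Step 7 (the proposed new reaction).** Possible failures: C5–H too weakly acidic for CsOH, O-alkylation, low ee, or base-mediated racemisation of 21. The fallback uses known chemistry, sets out from 17 and comes back at 21. It sets the same centre by the known cinchona phase-transfer alkylation of a glycolate and then builds the butenolide by Dieckmann cyclisation. The known pronucleophile 2-(benzhydryloxy)-1-(1-methyl-1H-imidazol-2-yl)ethan-1-one is alkylated with 17 (O-allyl-N-(2,3,4-trifluorobenzyl)hydrocinchoninium bromide 10 mol%, the pseudoenantiomeric series that leads to (R); CsOH·H2O, CH2Cl2/hexane, −40 °C) to give (2R,4Z)-2-(benzhydryloxy)-5-iodo-4-methyl-1-(1-methyl-1H-imidazol-2-yl)pent-4-en-1-one F2. MeOTf converts it into 2-[(2R,4Z)-2-(benzhydryloxy)-5-iodo-4-methylpent-4-enoyl]-1,3-dimethyl-1H-imidazol-3-ium trifluoromethanesulfonate F3, which MeOH/i-Pr2NEt turns into methyl (2R,4Z)-2-(benzhydryloxy)-5-iodo-4-methylpent-4-enoate F4. CF3CO2H/Et3SiH (CH2Cl2, 0 °C; the alkenyl iodide is acid-stable) removes the benzhydryl group to give methyl (2R,4Z)-2-hydroxy-5-iodo-4-methylpent-4-enoate F5. Propanoyl chloride/pyridine gives methyl (2R,4Z)-5-iodo-4-methyl-2-(propanoyloxy)pent-4-enoate F6. LiN(SiMe3)2 (2.2 equiv, THF, −78 °C) closes the ring to (R)-4-hydroxy-5-[(Z)-3-iodo-2-methylprop-2-en-1-yl]-3-methylfuran-2(5H)-one F7. Mitsunobu etherification with 19 (PPh3, DIAD) then returns to 21.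

**Step 8 (zinc insertion and Negishi coupling).** Possible failures: sluggish insertion into the alkyl bromide, E/Z erosion of the homoallylic zinc reagent, or β-hydride elimination. The fallback sets out from 13 and comes back at 24; it replaces the organozinc by a borane. KOt-Bu (THF, 0 °C) eliminates HBr from 13 to give 2-(furan-3-ylmethyl)-4-[(E)-4-methylhexa-3,5-dien-1-yl]furan F8. 9-BBN adds to its terminal alkene to give 9-{(E)-6-[5-(furan-3-ylmethyl)furan-3-yl]-3-methylhex-3-en-1-yl}-9-borabicyclo[3.3.1]nonane F9. B-alkyl Suzuki–Miyaura coupling of F9 with 21 (Pd(dppf)Cl2, AsPh3, Cs2CO3, DMF/THF/H2O, rt) gives 24.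

**Step 1 (tosylhydrazone/boronic acid coupling).** Possible failures: ring opening of the furyl diazo compound or carbene, or protodeboronation of 3. The fallback sets out from 1 and comes back at 6. 3-Furyllithium (3-bromofuran, n-BuLi, THF, −78 °C) adds to 1 to give (4-bromofuran-2-yl)(furan-3-yl)methanol F1, a racemic carbinol whose centre is erased at once. Ionic hydrogenation (Et3SiH, CF3CO2H, CH2Cl2, −20 °C) then gives 6.

## Further compounds

F1 | step 1 | (4-bromofuran-2-yl)(furan-3-yl)methanol (racemate) | OC(c1cc(Br)co1)c1ccoc1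
F2 | step 7 | (2R,4Z)-2-(benzhydryloxy)-5-iodo-4-methyl-1-(1-methyl-1H-imidazol-2-yl)pent-4-en-1-one | Cn1ccnc1C(=O)[C@@H](C/C(C)=C\I)OC(c1ccccc1)c1ccccc1
F3 | step 7 | 2-[(2R,4Z)-2-(benzhydryloxy)-5-iodo-4-methylpent-4-enoyl]-1,3-dimethyl-1H-imidazol-3-ium trifluoromethanesulfonate | C[n+]1ccn(C)c1C(=O)[C@@H](C/C(C)=C\I)OC(c1ccccc1)c1ccccc1.[O-]S(=O)(=O)C(F)(F)F
F4 | step 7 | methyl (2R,4Z)-2-(benzhydryloxy)-5-iodo-4-methylpent-4-enoate | COC(=O)[C@@H](C/C(C)=C\I)OC(c1ccccc1)c1ccccc1
F5 | step 7 | methyl (2R,4Z)-2-hydroxy-5-iodo-4-methylpent-4-enoate | COC(=O)[C@@H](C/C(C)=C\I)O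
F6 | step 7 | methyl (2R,4Z)-5-iodo-4-methyl-2-(propanoyloxy)pent-4-enoate | COC(=O)[C@@H](C/C(C)=C\I)OC(=O)CC
F7 | step 7 | (R)-4-hydroxy-5-[(Z)-3-iodo-2-methylprop-2-en-1-yl]-3-methylfuran-2(5H)-one | CC1=C(O)[C@@H](C/C(C)=C\I)OC1=O
F8 | step 8 | 2-(furan-3-ylmethyl)-4-[(E)-4-methylhexa-3,5-dien-1-yl]furan | C=C/C(C)=C/CCc1coc(Cc2ccoc2)c1
F9 | step 8 | 9-{(E)-6-[5-(furan-3-ylmethyl)furan-3-yl]-3-methylhex-3-en-1-yl}-9-borabicyclo[3.3.1]nonane | B1(CC/C(C)=C/CCc2coc(Cc3ccoc3)c2)C2CCCC1CCC2
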